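Flasks beta and eta are neighbours that differ in the scavenger charge, which leaves you asking whether the extra scavenger buys conversion.

all flasks: substrate 20 mM; coupling partner 60.0 mM; time 2.5 h
- beta: scavenger 6.00 mM
- eta: scavenger 9.00 mM

    substrate + released group ⇌ idle adduct, settled at all times (K1 = 110 M⁻¹)
    intermediate → product (k2 = 0.0095 min⁻¹)
    scavenger + released group → scavenged by-product (k3 = 16 M⁻¹ min⁻¹)
    substrate + coupling partner → intermediate + released group (k4 = 0.24 M⁻¹ min⁻¹)

- part of the substrate that has reacted at the end, beta
- part of the substrate that has reacted at the end, eta
- what raising the concentration of scavenger from its lowest to its highest value here does to the part of the substrate that has reacted (changes below 5 percentage points count as none) (no change / it falls / it rises)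

- released group is meant together with its idle adduct
- what has gone from substrate into another species counts as reacted, even if it can come back
- run time (beta): 2.5 h

Idle adduct counts as reacted, so work with the fraction left as free substrate. With the coupling partner in excess, the coupling step is pseudo-first-order, and the fraction left is the exponential of minus the exposure, meaning the rate constant of coupling times c(coupling partner) times the time, 2.16 in either flask, which leaves 11.5%. But the reaction can eat a third of the coupling partner, and taking it at its middle level lowers the exposure to 1.84 and leaves 15.9%.

The next doubt is the adduct: the binding constant times c(substrate) at the start of beta is 2.2, no small number. In beta as charged, the half-life of free released group by the scavenger step alone is 0.12 h against 0.80 h for substrate by the coupling step alone, but both scavenger charges stand below the substrate charge, so once more substrate has coupled than scavenger was charged, released group is left over. Call x the binding constant times c(free released group). By this estimate, group released minus scavenger charged, shared with the adduct, gives at the end of the run x of 0.883 in beta and 0.638 in eta.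

This cuts both ways. Binding moves substrate out of the free form, and in this reckoning that adds the logarithm of 1 + x to the exponent. It also shields that substrate from coupling, which, with x growing steadily from zero, takes away the exposure times 1 minus that logarithm over x. The net gain is 0.111 in beta and 0.0764 in eta, so I commit to 85.8% reacted in beta and 85.3% in eta, a shift of −0.5 percentage points, which is no change by the margin.

The forecast gave 86% for beta, 88% for eta, which differs from mine on eta, and no change, holding that the released group "only moderately slows things by holding some substrate as adduct".

The simulation gives 85.0% for beta and 84.5% for eta, a shift of −0.57 points, so no change. At the end, idle adduct holds 10.9% of the charged substrate in beta and 8.04% in eta. Now read beta at 1.5 h: the exposure, scaled to that time with the coupling partner midway between its charge and the 80% remaining, is 1.17, and the 3.96 mM of free released group gives x of 0.436, so the same reckoning leaves 26.4%, and that flask holds 28% as free substrate.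

(All constants were drawn at random within sensible limits; the rest is arithmetic.)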